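**Plan**
- Retrosynthesis: the C3–C1′ bond and the O1–C2 bond of the pyranone ring are cut together. This gives an o-hydroxyaryl enaminone and 1,2,4-trimethoxybenzene as two C–H partners. The C6–prenyl bond is then cut (para-Claisen–Cope), then the prenyl and MOM ethers, back to 2′,6′-dihydroxy-4′-methoxyacetophenone.
- Enabling feature: C3 is the α-carbon of the vinylogous ester/amide O1–C2=C3–C4=O. C1′ is the ring-B carbon para to the 4′-OMe and ortho to the 2′-OMe, that is C5 of 1,2,4-trimethoxybenzene. Both are donor carbons, and the low oxidation potential of the tri-oxygenated ring B lets an anode join them through a radical cation.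
- Forward order: ring A is bought, and a MOM ether marks the oxygen that becomes 5-OH. The prenyl group moves from O to C6 by two [3,3] shifts and DMF-DMA adds C2. The anodic coupling attaches ring B, ring C (the pyranone) closes in the same flask, and the MOM group is removed.
- Stereochemistry: there is none to set. The position of the prenyl group and the direction of ring closure are fixed by the MOM ether.

Key step: step 5

Remark: the target has no stereocentre and its only non-ring double bond (C=CMe2) has no E/Z forms, so the route delivers the achiral compound as drawn. Compounds 1 and 8 are taken as commercially available.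

**Step 1**
Reactants: 1 2′,6′-dihydroxy-4′-methoxyacetophenone
Product: 2 1-[2-hydroxy-4-methoxy-6-(methoxymethoxy)phenyl]ethan-1-one
Conditions: MOMCl (1.05 equiv), i-Pr2NEt, CH2Cl2, 0 °C → rt
Reagents that add atoms: chloromethyl methyl ether (MOMCl), COCCl
Why: Williamson-type MOM ether formation on the symmetric diol should stop at the mono-ether, because the remaining hydroxyl is then locked in the hydrogen bond to the acetyl carbonyl and is much less nucleophilic.

**Step 2**
Reactants: 2 1-[2-hydroxy-4-methoxy-6-(methoxymethoxy)phenyl]ethan-1-one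
Product: 3 1-[4-methoxy-2-(methoxymethoxy)-6-(3-methylbut-2-en-1-yloxy)phenyl]ethan-1-one
Conditions: prenyl bromide, K2CO3, DMF, 50 °C
Reagents that add atoms: prenyl bromide (1-bromo-3-methylbut-2-ene), CC(C)=CCBr
Why: Williamson O-alkylation, in which carbonate in a polar aprotic solvent deprotonates the chelated phenol and the allylic bromide is attacked at oxygen (SN2), as is usual for protected 2-hydroxyacetophenones.

**Step 3**
Reactants: 3 1-[4-methoxy-2-(methoxymethoxy)-6-(3-methylbut-2-en-1-yloxy)phenyl]ethan-1-one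
Product: 6 1-[6-hydroxy-4-methoxy-2-(methoxymethoxy)-3-(3-methylbut-2-en-1-yl)phenyl]ethan-1-one, via ortho-dienone 4 (not isolated), via para-dienone 5 (not isolated)
Conditions: PhNEt2, 200 °C, sealed tube, Ar
Reagents that add atoms: none
Why: Aromatic para-Claisen–Cope rearrangement, in which the [3,3] shift to the only free ortho carbon gives dienone 4, a second [3,3] (Cope) shift passes the crowded 1,1-dimethylallyl group to the para carbon (the CH between OMe and OMOM) to give 5, and enolisation restores the chelated phenol, so the prenyl group should end beside the MOM-protected oxygen and the free hydroxyl is the one remote from it.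

**Step 4**
Reactants: 6 1-[6-hydroxy-4-methoxy-2-(methoxymethoxy)-3-(3-methylbut-2-en-1-yl)phenyl]ethan-1-one
Product: 7 (2E)-3-(dimethylamino)-1-[6-hydroxy-4-methoxy-2-(methoxymethoxy)-3-(3-methylbut-2-en-1-yl)phenyl]prop-2-en-1-one
Conditions: DMF-DMA, toluene, 90 °C
Reagents that add atoms: N,N-dimethylformamide dimethyl acetal (DMF-DMA), COC(OC)N(C)C
Why: Condensation of the methyl ketone with the amide acetal (enaminone formation) should give the E-configured vinylogous amide with the hydrogen-bonded phenol left free, as in the standard chromone synthesis from 2-hydroxyacetophenones.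

**Step 5**
Reactants: 7 (2E)-3-(dimethylamino)-1-[6-hydroxy-4-methoxy-2-(methoxymethoxy)-3-(3-methylbut-2-en-1-yl)phenyl]prop-2-en-1-one; 8 1,2,4-trimethoxybenzene
Product: 11 7-methoxy-5-(methoxymethoxy)-6-(3-methylbut-2-en-1-yl)-3-(2,4,5-trimethoxyphenyl)-4H-chromen-4-one, via α-aryl enaminone 9 (not isolated), via 2-(dimethylamino)chromanone aminal 10 (not isolated)
Conditions: 8 (3 equiv), undivided cell, graphite anode, Pt cathode (H2 evolution), n-Bu4NPF6 (0.1 M), HFIP–CH2Cl2 (4:1), anode held at the first oxidation wave of 8 (ca. +1.1 V vs SCE), ca. 2.2 F mol−1, rt; then 40 °C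
Reagents that add atoms: none
Why: Proposed new method: anodic one-electron oxidation in HFIP turns 1,2,4-trimethoxybenzene into a persistent radical cation that is attacked at its C5 (para to one OMe, ortho to another) by the nucleophilic α-carbon of the vinylogous amide 7, and loss of a second electron and two protons gives the α-aryl enaminone 9; should 7 be oxidised first, its radical cation is trapped by neutral 8 at the same two carbons (as in SOMO-type α-arylation), so both manifolds converge on the C3–C1′ bond. The closest known reaction types are the electrochemical domino C–H functionalisation/chromone annulation of o-hydroxyaryl enaminones (C–S, C–Se and C–halogen bond formation) and the anodic dehydrogenative phenol–arene and arene–arene cross-couplings in HFIP; new here is the C–C union of an enaminone with an arene C–H partner. The pyranone ring then closes as in the deoxybenzoin/DMF-DMA isoflavone synthesis: 6-endo-trig oxa-Michael addition of the phenol oxygen to the aminomethylene carbon (6-exo-trig on the iminium tautomer) gives aminal 10, and β-elimination of dimethylamine aromatises the ring. No stereocentre is formed. The step needs cross- over homo-coupling, regioselectivity at C5 of 8 and chemoselectivity over the prenyl double bond and ring A: excess 8 and the much higher nucleophilicity of the enaminone carbon compared with neutral 8 favour the cross-product, C5 is the innate site of electrophilic substitution and of radical-cation coupling of 8, and potential control keeps the cell below the oxidation of the trisubstituted alkene and of the acyl-deactivated ring A, while the product, whose new aryl ring carries the electron-poor chromonyl group, should be harder to oxidise than 8.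

**Step 6**
Reactants: 11 7-methoxy-5-(methoxymethoxy)-6-(3-methylbut-2-en-1-yl)-3-(2,4,5-trimethoxyphenyl)-4H-chromen-4-one
Product: 12 5-hydroxy-7-methoxy-6-(3-methylbut-2-en-1-yl)-3-(2,4,5-trimethoxyphenyl)-4H-chromen-4-one
Conditions: 3 M aq HCl, MeOH–THF, 40 °C
Reagents that add atoms: none
Why: Acid-catalysed acetal solvolysis (MOM cleavage) should be fast for the 5-O-MOM group peri to the C4 carbonyl, and the freed phenol is tied up in the hydrogen bond to that carbonyl, which disfavours its addition to the prenyl double bond under these mild conditions.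

**Compound list**
1 | 2′,6′-dihydroxy-4′-methoxyacetophenone | CC(=O)c1c(O)cc(OC)cc1O | starting material
2 | 1-[2-hydroxy-4-methoxy-6-(methoxymethoxy)phenyl]ethan-1-one | CC(=O)c1c(O)cc(OC)cc1OCOC | intermediate
3 | 1-[4-methoxy-2-(methoxymethoxy)-6-(3-methylbut-2-en-1-yloxy)phenyl]ethan-1-one | CC(=O)c1c(OCC=C(C)C)cc(OC)cc1OCOC | intermediate
4 | ortho-dienone: 2-acetyl-5-methoxy-3-(methoxymethoxy)-6-(2-methylbut-3-en-2-yl)cyclohexa-2,4-dien-1-one (racemic, transient) | CC(=O)C1=C(OCOC)C=C(OC)C(C(C)(C)C=C)C1=O | intermediate (not isolated)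
5 | para-dienone: 2-acetyl-5-methoxy-3-(methoxymethoxy)-4-(3-methylbut-2-en-1-yl)cyclohexa-2,5-dien-1-one (racemic, transient) | CC(=O)C1=C(OCOC)C(CC=C(C)C)C(OC)=CC1=O | intermediate (not isolated)
6 | 1-[6-hydroxy-4-methoxy-2-(methoxymethoxy)-3-(3-methylbut-2-en-1-yl)phenyl]ethan-1-one | CC(=O)c1c(O)cc(OC)c(CC=C(C)C)c1OCOC | intermediate
7 | (2E)-3-(dimethylamino)-1-[6-hydroxy-4-methoxy-2-(methoxymethoxy)-3-(3-methylbut-2-en-1-yl)phenyl]prop-2-en-1-one | CN(C)/C=C/C(=O)c1c(O)cc(OC)c(CC=C(C)C)c1OCOC | intermediate
8 | 1,2,4-trimethoxybenzene | COc1ccc(OC)c(OC)c1 | starting material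
9 | α-aryl enaminone: 3-(dimethylamino)-1-[6-hydroxy-4-methoxy-2-(methoxymethoxy)-3-(3-methylbut-2-en-1-yl)phenyl]-2-(2,4,5-trimethoxyphenyl)prop-2-en-1-one (alkene geometry not defined, transient) | CN(C)C=C(C(=O)c1c(O)cc(OC)c(CC=C(C)C)c1OCOC)c1cc(OC)c(OC)cc1OC | intermediate (not isolated)
10 | aminal: 2-(dimethylamino)-7-methoxy-5-(methoxymethoxy)-6-(3-methylbut-2-en-1-yl)-3-(2,4,5-trimethoxyphenyl)chroman-4-one (mixture of stereoisomers, transient) | CN(C)C1Oc2cc(OC)c(CC=C(C)C)c(OCOC)c2C(=O)C1c1cc(OC)c(OC)cc1OC | intermediate (not isolated)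
11 | 7-methoxy-5-(methoxymethoxy)-6-(3-methylbut-2-en-1-yl)-3-(2,4,5-trimethoxyphenyl)-4H-chromen-4-one | COCOc1c(CC=C(C)C)c(OC)cc2occ(-c3cc(OC)c(OC)cc3OC)c(=O)c12 | intermediate
12 | 5-hydroxy-7-methoxy-6-(3-methylbut-2-en-1-yl)-3-(2,4,5-trimethoxyphenyl)-4H-chromen-4-one | COc1cc(OC)c(-c2coc3cc(OC)c(CC=C(C)C)c(O)c3c2=O)cc1OC | target

**Count**
Total steps: 6. Longest linear sequence: 6 steps (1 → 12); compound 8 is used as bought.

**Steps most likely to fail**

Step 5. The arene radical cation may homo-couple instead of being captured by the enaminone. The product, the liberated amine or ring A with its prenyl group may be oxidised further. The MOM ether may be lost in the acidic anode layer, or the annulation may stall at the enaminone stage. The fallback uses known chemistry and sets out from 7. Iodine in chloroform at room temperature should bring about the established iodocyclisation of o-hydroxyaryl enaminones to 3-iodo-7-methoxy-5-(methoxymethoxy)-6-(3-methylbut-2-en-1-yl)-4H-chromen-4-one F1, with the liberated dimethylamine buffering the hydrogen iodide. Suzuki–Miyaura coupling of F1 with commercial (2,4,5-trimethoxyphenyl)boronic acid (COc1cc(OC)c(B(O)O)cc1OC) under Pd(dppf)Cl2, Na2CO3, DME–water at 80 °C should then give 11, where the route is rejoined.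

Step 3. Dienone 4 may enolise before the Cope shift, leaving a 1,1-dimethylallyl group on the ortho carbon. The prenyl or MOM group may also be lost thermally at 200 °C. The fallback abandons the sigmatropic delivery for a cross-coupling and sets out from 1.
- Mono-silylation (TBSCl, imidazole, DMF) should give 1-[2-(tert-butyldimethylsilyloxy)-6-hydroxy-4-methoxyphenyl]ethan-1-one F2.
- N-iodosuccinimide in MeCN should iodinate ortho to the free hydroxyl and away from the bulky silyl ether, giving 1-[6-(tert-butyldimethylsilyloxy)-2-hydroxy-3-iodo-4-methoxyphenyl]ethan-1-one F3.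
- MOMCl with i-Pr2NEt should cap the iodine-flanked hydroxyl to give 1-[6-(tert-butyldimethylsilyloxy)-3-iodo-4-methoxy-2-(methoxymethoxy)phenyl]ethan-1-one F4.
- Stille coupling with tributyl(3-methylbut-2-en-1-yl)stannane (CC(C)=CC[Sn](CCCC)(CCCC)CCCC), Pd(PPh3)4, DMF, 90 °C should give 1-[6-(tert-butyldimethylsilyloxy)-4-methoxy-2-(methoxymethoxy)-3-(3-methylbut-2-en-1-yl)phenyl]ethan-1-one F5.
- TBAF in THF at 0 °C should free the remote phenol and return the route to 6.

Step 6. The freed 5-hydroxyl may add to the neighbouring prenyl double bond under acid catalysis (chroman formation), or HCl/MeOH may add across that double bond. The fallback replaces the acid-labile marker group by a fluoride-labile one and therefore sets out from 1.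
- SEMCl with i-Pr2NEt should give 1-(2-hydroxy-4-methoxy-6-{[2-(trimethylsilyl)ethoxy]methoxy}phenyl)ethan-1-one F6.
- Prenyl bromide with K2CO3 should give 1-[4-methoxy-2-(3-methylbut-2-en-1-yloxy)-6-{[2-(trimethylsilyl)ethoxy]methoxy}phenyl]ethan-1-one F7.
- Heating in PhNEt2 should lead, by way of the SEM-bearing ortho-dienone F8 and the SEM-bearing para-dienone F9, to 1-[6-hydroxy-4-methoxy-3-(3-methylbut-2-en-1-yl)-2-{[2-(trimethylsilyl)ethoxy]methoxy}phenyl]ethan-1-one F10.
- DMF-DMA should give (2E)-3-(dimethylamino)-1-[6-hydroxy-4-methoxy-3-(3-methylbut-2-en-1-yl)-2-{[2-(trimethylsilyl)ethoxy]methoxy}phenyl]prop-2-en-1-one F11.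
- The anodic coupling with 8 should pass through the SEM-bearing α-aryl enaminone F12 and the SEM-bearing 2-(dimethylamino)chromanone aminal F13 to 7-methoxy-6-(3-methylbut-2-en-1-yl)-3-(2,4,5-trimethoxyphenyl)-5-{[2-(trimethylsilyl)ethoxy]methoxy}-4H-chromen-4-one F14.
- TBAF in THF/DMPU at 50 °C should then cleave the SEM ether without any acid and give 12 directly.

**Further compounds**
F1 | step 5 | 3-iodo-7-methoxy-5-(methoxymethoxy)-6-(3-methylbut-2-en-1-yl)-4H-chromen-4-one | COCOc1c(CC=C(C)C)c(OC)cc2occ(I)c(=O)c12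
F2 | step 3 | 1-[2-(tert-butyldimethylsilyloxy)-6-hydroxy-4-methoxyphenyl]ethan-1-one | CC(=O)c1c(O)cc(OC)cc1O[Si](C)(C)C(C)(C)C
F3 | step 3 | 1-[6-(tert-butyldimethylsilyloxy)-2-hydroxy-3-iodo-4-methoxyphenyl]ethan-1-one | CC(=O)c1c(O)c(I)c(OC)cc1O[Si](C)(C)C(C)(C)C
F4 | step 3 | 1-[6-(tert-butyldimethylsilyloxy)-3-iodo-4-methoxy-2-(methoxymethoxy)phenyl]ethan-1-one | CC(=O)c1c(OCOC)c(I)c(OC)cc1O[Si](C)(C)C(C)(C)C
F5 | step 3 | 1-[6-(tert-butyldimethylsilyloxy)-4-methoxy-2-(methoxymethoxy)-3-(3-methylbut-2-en-1-yl)phenyl]ethan-1-one | CC(=O)c1c(OCOC)c(CC=C(C)C)c(OC)cc1O[Si](C)(C)C(C)(C)C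
F6 | step 6 | 1-(2-hydroxy-4-methoxy-6-{[2-(trimethylsilyl)ethoxy]methoxy}phenyl)ethan-1-one | CC(=O)c1c(O)cc(OC)cc1OCOCC[Si](C)(C)C
F7 | step 6 | 1-[4-methoxy-2-(3-methylbut-2-en-1-yloxy)-6-{[2-(trimethylsilyl)ethoxy]methoxy}phenyl]ethan-1-one | CC(=O)c1c(OCC=C(C)C)cc(OC)cc1OCOCC[Si](C)(C)C
F8 | step 6 | SEM-bearing ortho-dienone: 2-acetyl-5-methoxy-6-(2-methylbut-3-en-2-yl)-3-{[2-(trimethylsilyl)ethoxy]methoxy}cyclohexa-2,4-dien-1-one (racemic, transient) | CC(=O)C1=C(OCOCC[Si](C)(C)C)C=C(OC)C(C(C)(C)C=C)C1=O
F9 | step 6 | SEM-bearing para-dienone: 2-acetyl-5-methoxy-4-(3-methylbut-2-en-1-yl)-3-{[2-(trimethylsilyl)ethoxy]methoxy}cyclohexa-2,5-dien-1-one (racemic, transient) | CC(=O)C1=C(OCOCC[Si](C)(C)C)C(CC=C(C)C)C(OC)=CC1=O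
F10 | step 6 | 1-[6-hydroxy-4-methoxy-3-(3-methylbut-2-en-1-yl)-2-{[2-(trimethylsilyl)ethoxy]methoxy}phenyl]ethan-1-one | CC(=O)c1c(O)cc(OC)c(CC=C(C)C)c1OCOCC[Si](C)(C)C
F11 | step 6 | (2E)-3-(dimethylamino)-1-[6-hydroxy-4-methoxy-3-(3-methylbut-2-en-1-yl)-2-{[2-(trimethylsilyl)ethoxy]methoxy}phenyl]prop-2-en-1-one | CN(C)/C=C/C(=O)c1c(O)cc(OC)c(CC=C(C)C)c1OCOCC[Si](C)(C)C
F12 | step 6 | SEM-bearing α-aryl enaminone: 3-(dimethylamino)-1-[6-hydroxy-4-methoxy-3-(3-methylbut-2-en-1-yl)-2-{[2-(trimethylsilyl)ethoxy]methoxy}phenyl]-2-(2,4,5-trimethoxyphenyl)prop-2-en-1-one (transient) | CN(C)C=C(C(=O)c1c(O)cc(OC)c(CC=C(C)C)c1OCOCC[Si](C)(C)C)c1cc(OC)c(OC)cc1OC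
F13 | step 6 | SEM-bearing aminal: 2-(dimethylamino)-7-methoxy-6-(3-methylbut-2-en-1-yl)-3-(2,4,5-trimethoxyphenyl)-5-{[2-(trimethylsilyl)ethoxy]methoxy}chroman-4-one (mixture of stereoisomers, transient) | CN(C)C1Oc2cc(OC)c(CC=C(C)C)c(OCOCC[Si](C)(C)C)c2C(=O)C1c1cc(OC)c(OC)cc1OC
F14 | step 6 | 7-methoxy-6-(3-methylbut-2-en-1-yl)-3-(2,4,5-trimethoxyphenyl)-5-{[2-(trimethylsilyl)ethoxy]methoxy}-4H-chromen-4-one | C[Si](C)(C)CCOCOc1c(CC=C(C)C)c(OC)cc2occ(-c3cc(OC)c(OC)cc3OC)c(=O)c12
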